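How much scavenger must be in the flask from the start so that just half of the starting material has reacted at 3.0 d?

starting material 1.6 M; reagent 0.960 M; free catalyst 4.2 mM; time 3.0 d

- the concentration of scavenger at which the part of the starting material that has reacted at 3.0 d is just 50%, in M

- what is said of released group includes idle adduct
- the amount of scavenger is what is sought; it is there from the start
- what has gone from starting material into another species counts as reacted, even if it can come back
- run time (flask): 3.0 d

    catalyst intermediate C → free catalyst + target (k1 = 0.32 /s)
    reagent + catalyst intermediate A ⇌ catalyst intermediate B (K2 = 0.52 /M, k2 = 0.97 /M/s)
    scavenger + released group → scavenged by-product (k3 = 1.2 × 10⁻⁴ /M/s)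
    catalyst intermediate B → released group + catalyst intermediate C (k4 = 0.028 /s)
    starting material + free catalyst ⇌ catalyst intermediate A (K5 = 0.31 /M, k5 = 0.018 /M/s)
    reagent + released group ⇌ idle adduct, settled at all times (K6 = 48 /M)

I keep the books on the reagent, the limiting reagent here, since its 0.960 M stands against 1.6 M of starting material. The target point means x = 0.800 M reacted, and each mole reacted takes one reagent, which leaves 0.160 M, either free (b) or held in idle adduct. The catalyst forms hold at most 4.2 mM, so I leave them out of the books. Each mole reacted also gives one released group, which is either scavenged or sitting on a reagent as adduct; for now I set aside the part that is free. The books then close with D = 2x − c + b, where D is the released group scavenged and c the reagent charged.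

I assume the leftover splits evenly, so b = 0.0800 M, and D comes to 0.720 M. This scavenging debt is the amount of scavenger that must be used up by the asked time. An even split puts free released group at 1/K6, 0.0208 M, a part I leave out of the debt. If I hold that level over the whole run, which is my assumption, the scavenger decays pseudo-first-order with time constant K6/k3 = 4.63 d. On that assumption it loses a fraction 0.477 of its charge in 3.0 d, so I commit to debt over fraction, 1.51 M.

The forecast gives 1.45 M, within 1.1 M to 1.9 M, from a "rough hand march of the steady-state catalytic rate against the slow scavenging", and my figure stands a little higher.

The simulation gives 1.42 M, which is 0.0900 M less than my reckoning and 0.888 of the starting material charged. At 1.50 d this flask has used 38.5% of its starting material and keeps 15.6% of its reagent free, so the debt then reads 0.422 M. Scavenger still free at that time is 72.5% of its charge, which means 0.391 M has gone.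

(The numbers of this flask are those of an exercise; the flask was simulated.)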